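I decide to sort the given numbers by what an error in each does to the product before I touch the row.

common to all: starting material 0.20 mM; protic impurity 0.00400 mM; time 12 s

| charge | partner |
|---|---|
| beta | 1.00 equiv |
| zeta | 1.50 equiv |
| eta | 2.00 equiv |
| delta | 3.00 equiv |
| alpha | 5.00 equiv |

    intermediate A → product (k1 = 0.0716 /s)
    intermediate B ⇌ intermediate D (K2 = 4.90, k2 = 0.0809 /s)
    starting material + partner → intermediate A (k3 = 919 /M/s)
    partner + intermediate A ⇌ intermediate C (K4 = 9270 /M, k4 = 1260 /M/s)
    intermediate A ⇌ intermediate B (K5 = 0.464, k5 = 0.535 /s)
    partner + protic impurity → quenched reagent (k6 = 44500 /M/s)

* amount of product at the end, in percent of the starting material charged for beta, zeta, eta, delta, alpha, in this order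
* how that number moves from the first to the last of them (hardly changes / rises, then falls / falls all the way / falls, then rises / rises all the way)

- "hardly changes" means that all values lie within two and a half points (for a concentration: within two and a half percent of the largest)
- run time (beta): 12 s

Let P be the free partner concentration, K_C the constant 9270 /M that binds partner and intermediate A into intermediate C, K_B the constant 0.464 between intermediate A and intermediate B, and k_P the constant 0.0716 /s of intermediate A going to product.

I test the numbers on alpha, the flask with the most partner. The impurity is 2.00% of the starting material charge, so I let it and its quench constant go. Starting material has a half-life of 0.754 s on alpha with partner as charged, shorter than the run, so an error in its constant shifts the end little there. Intermediates A and B exchange with a half-life of 0.411 s, again shorter than the run, so their rate constant can be loose while K_B counts. An error in k_P passes straight into the product, and one in K_C also passes in on alpha, as the next step shows.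

On alpha, one equivalent of partner goes into making intermediate A and up to one more sits in intermediate C, so I take P as 0.600 mM. Then K_C P is 5.56, well above one plus K_B. The rate of product formation on alpha therefore runs close to order minus one in free partner, with intermediate C as the resting state. One over the sum of one, K_B and K_C P comes to 0.142. This free share, the fraction of the pool of intermediates A, B and C standing as intermediate A, is what I carry. With the whole charge in the pool, k_P times the free share times the run gives 12.2% product on alpha. I stop there, since P falls through the run on beta.

The forecast gives 19%, 22%, 21%, 16% and 10%, shape rises, then falls, holding that “excess partner parks A as the off-path complex C”. Its alpha value is below mine.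

The simulation gives 16.1%, 18.8%, 19.3%, 17.5% and 12.8%, shape rises, then falls, turning at 1.9 equiv.

On alpha at 12.0 s, intermediate C holds 67.2% and intermediate A 10.1%, a free share of 0.124 against my 0.142. Taking the path to intermediate C away turns the fall of 6.6 percentage points from eta to alpha into a rise of 6.8 points, and that change would make the forecast's shape wrong. On delta, the partner left at 12.0 s, 50% of its charge, gives a free share of 0.235, so by the product step alone, with partner held there, the pool has a half-life of 41.2 s, longer than the run.

(The rate constants were chosen freely; the flask was simulated.)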